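**Retrosynthetic overview**
1. The target is epiguibourtinidol-(4β→8)-epicatechin: upper flavan = rings A (benzo), B (4-hydroxyphenyl), C (pyran), 2R,3R,4R; lower flavan = rings D (benzo), E (catechol), F (pyran), 2R,3R. Six benzyl ethers are removed last; before that the C4(ring C)–C8(ring D) bond is made by flavan-4-yl cation/Friedel–Crafts union of 21 with 14.
2. Ring F is cut at C4–C3 and O1–C2: an ortho-quinone methide of ring D (O1=C8a–C4a=C4H2, from salicyl alcohol 11) plus a Z-alkenyl boronate carrying ring E (C2=C3). Oxidation of the C3–B bond then gives the 3-OH.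
3. Enabling feature: on ring D the phenolic oxygen O1 (on C8a) is ortho to the C4 methylene (on C4a), a latent 1-oxadiene. The cis C2-aryl/C3-hydroxyl pair of ring F maps onto a Z-alkene whose boron is the masked, polarity-reversed 3-OH.
4. Ring C of the upper unit comes from a domino oxa-Michael–Henry reaction of a salicylaldehyde with a nitrostyrene, reductive Nef reaction and cis-selective hydride reduction; C4 is then activated with DDQ.
5. Order of ring formation: ring F (step 7), ring C (step 8), then the C4–C8 union (step 12) and deprotection (step 13).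

Key step: step 7

Remark: the ligand built from isopinocampheylamine is defined as the enantiomer that exposes the alkene face leading to 2R,3R; both enantiomers of the amine are equally available.
Remark: in step 8 the (S)-configured amine catalyst is assumed to give 2R; otherwise its mirror image is used.

Step 1
Reactants: 1 isopinocampheylamine as a single enantiomer; 2 benzyl bromoacetate (2.2 equiv)
Product: 3 dibenzyl N-(isopinocampheyl)iminodiacetate
Conditions: K2CO3, MeCN, 70 °C
Reagents that add atoms: none
Why: Twofold SN2 N-alkylation of the primary amine by the α-bromo ester should stop at the tertiary amine because the bulky isopinocampheyl group disfavours quaternisation, and the four pinane stereocentres are not touched.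

Step 2
Reactants: 3 dibenzyl N-(isopinocampheyl)iminodiacetate
Product: 4 N-(isopinocampheyl)iminodiacetic acid
Conditions: H2 (1 atm), 10% Pd/C, MeOH, rt
Reagents that add atoms: none
Why: Catalytic hydrogenolysis of the two benzyl esters frees the pinene-derived analogue of N-methyliminodiacetic acid without affecting the saturated pinane skeleton.

Step 3
Reactants: 5 3,4-bis(benzyloxy)benzaldehyde
Product: 6 1,2-bis(benzyloxy)-4-ethynylbenzene
Conditions: dimethyl (1-diazo-2-oxopropyl)phosphonate, K2CO3, MeOH, 0 °C to rt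
Reagents that add atoms: dimethyl (1-diazo-2-oxopropyl)phosphonate, CC(=O)C(=[N+]=[N-])P(=O)(OC)OC
Why: Seyferth–Gilbert homologation in the Ohira–Bestmann variant, in which the diazomethylphosphonate anion formed in situ adds to the aldehyde and Horner–Wadsworth–Emmons-type elimination, loss of N2 and 1,2-hydride shift give the terminal alkyne with the benzyl ethers intact.

Step 4
Reactants: 6 1,2-bis(benzyloxy)-4-ethynylbenzene; 4 N-(isopinocampheyl)iminodiacetic acid
Product: 8 (Z)-2-[3,4-bis(benzyloxy)phenyl]ethenylboronic acid N-(isopinocampheyl)iminodiacetate ester (tetracoordinate N→B cage), via Z-alkenyl catechol boronate 7 (not isolated)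
Conditions: catecholborane, [Rh(cod)Cl]2 (1.5 mol %), P(i-Pr)3 (6 mol %), Et3N, cyclohexane, rt; evaporate; then 4, toluene/DMSO, 90 °C
Reagents that add atoms: catecholborane, B1Oc2ccccc2O1
Why: Rhodium-catalysed trans-hydroboration of the terminal alkyne through a rhodium vinylidene should deliver the Z-alkenyl boronate, and exchange of the labile catechol ester for diacid 4 gives the air-stable tetracoordinate boronate with the Z geometry preserved.

Step 5
Reactants: 9 3,5-bis(benzyloxy)phenol
Product: 10 4,6-bis(benzyloxy)-2-hydroxybenzaldehyde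
Conditions: MgCl2, Et3N, paraformaldehyde, MeCN, reflux
Reagents that add atoms: paraformaldehyde (as formaldehyde), C=O
Why: Magnesium-phenoxide-directed ortho-formylation (Casnati–Skattebøl reaction) is specific for the positions ortho to the free phenol, which are equivalent here, so a single salicylaldehyde should result.

Step 6
Reactants: 10 4,6-bis(benzyloxy)-2-hydroxybenzaldehyde
Product: 11 3,5-bis(benzyloxy)-2-(hydroxymethyl)phenol
Conditions: NaBH4, THF/EtOH, 0 °C; used at once
Reagents that add atoms: none
Why: Chemoselective borohydride reduction of the aldehyde gives the ortho-hydroxybenzyl alcohol that is the neutral precursor of the ortho-quinone methide, and it is used without storage because such electron-rich salicyl alcohols self-condense.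

Step 7
Reactants: 11 3,5-bis(benzyloxy)-2-(hydroxymethyl)phenol; 8 Z-alkenyl boronate of ligand 4 (1.5 equiv, the one enantiomer that gives 14)
Product: 14 (2R,3R)-5,7-bis(benzyloxy)-2-[3,4-bis(benzyloxy)phenyl]chroman-3-ol (5,7,3',4'-tetra-O-benzyl-(−)-epicatechin), via ortho-quinone methide 12 (not isolated), via cis-3-boryl flavan 13 (not isolated)
Conditions: 8, 4 Å molecular sieves, 1,4-dioxane, 100 °C, slow addition of 11; then THF, aq. NaOH, 30% H2O2, 0 °C to rt
Reagents that add atoms: hydrogen peroxide, OO
Why: Proposed new method: heating dehydrates 11 to ortho-quinone methide 12, an electron-poor 1-oxadiene (O1=C8a–C4a=C4H2) that should add the electron-rich Z-alkene of 8 in an inverse-electron-demand hetero-Diels–Alder reaction, after which H2O2/NaOH cleaves the C3–B bond with retention; the closest known reaction types are the ortho-quinone methide/β-substituted styrene cycloaddition to 2-aryl-3-alkylchromans and the face-selective epoxidation of alkenyl boronates of pinene-derived iminodiacetic acid ligands. Ring F closes in a concerted, asynchronous six-membered [4+2] mode in which the C4–C3 bond leads and the O1–C2 bond follows. Regiochemistry follows from the positive charge that builds up at C2 in this transition state, which is stabilised by the 3,4-dialkoxyphenyl group and by hyperconjugation with the electron-rich sp3 C–B bond, while the tetracoordinate boron has no vacant orbital and so cannot divert the reaction to a Petasis-type alkenyl transfer. The cis relationship of C2 and C3 is controlled by suprafacial addition to the Z-alkene, and their absolute configuration (2R,3R after oxidation) by the isopinocampheyl group on nitrogen, which shields one face of the alkene. The step needs cis-stereospecificity, facial selectivity and suppression of Friedel–Crafts self-condensation of the quinone methide; these are secured by neutral thermal generation (no acid, hence no long-lived benzylic cation that could rotate), by the auxiliary, and by slow addition of 11 to an excess of 8, the only free phenol being the one that becomes O1.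

Step 8
Reactants: 15 4-(benzyloxy)-2-hydroxybenzaldehyde; 16 (E)-1-(benzyloxy)-4-(2-nitroethenyl)benzene
Product: 17 (2R)-7-(benzyloxy)-2-[4-(benzyloxy)phenyl]-3-nitro-2H-chromene
Conditions: (S)-2-[(1-methylimidazol-2-ylsulfanyl)methyl]pyrrolidine (20 mol %), salicylic acid (20 mol %), DMSO, rt
Reagents that add atoms: none
Why: Amine-catalysed domino oxa-Michael–Henry–dehydration, in which the phenol adds to the aryl-bearing carbon of the nitroalkene, the nitronate closes onto the iminium-activated aldehyde carbon and elimination gives the 3-nitro-2H-chromene, the chiral amine–acid pair controlling the face of the oxa-Michael addition and so setting C2 (R).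

Step 9
Reactants: 17 (2R)-7-(benzyloxy)-2-[4-(benzyloxy)phenyl]-3-nitro-2H-chromene
Product: 19 (2R)-7-(benzyloxy)-2-[4-(benzyloxy)phenyl]chroman-3-one, via sodium nitronate 18 (not isolated)
Conditions: NaBH4, THF/MeOH, −20 °C; then aq. TiCl3, NH4OAc, THF, 0 °C to rt
Reagents that add atoms: water, O
Why: Conjugate hydride reduction of the nitroalkene gives the nitronate, which a reductive Nef reaction with buffered aqueous TiCl3 should convert into the ketone under near-neutral conditions that leave the C2 stereocentre untouched.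

Step 10
Reactants: 19 (2R)-7-(benzyloxy)-2-[4-(benzyloxy)phenyl]chroman-3-one
Product: 20 (2R,3R)-7-(benzyloxy)-2-[4-(benzyloxy)phenyl]chroman-3-ol (7,4'-di-O-benzyl-epiguibourtinidol)
Conditions: LiBH(sec-Bu)3, LiBr, THF, −78 °C
Reagents that add atoms: none
Why: The bulky hydride should attack the C3 carbonyl from the face opposite to the C2 aryl group, as in the established conversion of benzylated flavan-3-ones into 2,3-cis flavan-3-ols, which sets C3 (R).

Step 11
Reactants: 20 (2R,3R)-7-(benzyloxy)-2-[4-(benzyloxy)phenyl]chroman-3-ol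
Product: 21 (2R,3R,4S)-7-(benzyloxy)-2-[4-(benzyloxy)phenyl]-4-(2-ethoxyethoxy)chroman-3-ol (4β, 3,4-trans)
Conditions: DDQ (1.5 equiv), 2-ethoxyethanol, CH2Cl2, rt
Reagents that add atoms: 2-ethoxyethanol, CCOCCO
Why: DDQ abstracts the C4 benzylic hydride next to the most electron-rich ring A (cation stabilised by the para 7-benzyloxy group and by O1) and the alcohol traps the cation trans to the 3-hydroxyl, the standard C4 activation of flavan-3-ols, the new C4 centre being lost again in step 12.

Step 12
Reactants: 21 (2R,3R,4S)-7-(benzyloxy)-2-[4-(benzyloxy)phenyl]-4-(2-ethoxyethoxy)chroman-3-ol; 14 5,7,3',4'-tetra-O-benzyl-(−)-epicatechin (3 equiv, excess recovered)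
Product: 22 (2R,3R,4R)-7-(benzyloxy)-2-[4-(benzyloxy)phenyl]-4-{(2R,3R)-5,7-bis(benzyloxy)-2-[3,4-bis(benzyloxy)phenyl]-3-hydroxychroman-8-yl}chroman-3-ol
Conditions: TMSOTf (0.3 equiv), CH2Cl2, −78 to −40 °C
Reagents that add atoms: none
Why: Lewis-acid ionisation of the C4 acetal gives the flavan-4-yl cation, which undergoes Friedel–Crafts attack by C8 of 14 (the most nucleophilic position of ring D when O5 and O7 are benzylated) from the β-face, anti to both the 3-hydroxyl and the 2-aryl group, setting C4 (R) with the 3,4-trans relationship.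

Step 13
Reactants: 22 hexa-O-benzyl dimer
Product: 23 (2R,3R,4R)-2-(4-hydroxyphenyl)-4-[(2R,3R)-2-(3,4-dihydroxyphenyl)-3,5,7-trihydroxychroman-8-yl]chroman-3,7-diol (target)
Conditions: H2 (1 atm), Pd(OH)2/C, THF/MeOH/H2O, rt
Reagents that add atoms: none
Why: Hydrogenolysis of the six benzyl ethers over Pd(OH)2/C, the usual last step of proanthocyanidin syntheses, should leave the interflavan C–C bond and all five stereocentres untouched.

**Compound list**
1 | isopinocampheylamine (one enantiomer; the SMILES of 1, 3, 4, 8 and 13 omit the stereocentres of the pinane unit) | CC1C(N)CC2CC1C2(C)C | starting material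
2 | benzyl bromoacetate | BrCC(=O)OCc1ccccc1 | starting material
3 | dibenzyl N-(isopinocampheyl)iminodiacetate | CC1C(N(CC(=O)OCc3ccccc3)CC(=O)OCc3ccccc3)CC2CC1C2(C)C | intermediate
4 | N-(isopinocampheyl)iminodiacetic acid | CC1C(N(CC(=O)O)CC(=O)O)CC2CC1C2(C)C | intermediate
5 | 3,4-bis(benzyloxy)benzaldehyde | O=Cc1ccc(OCc2ccccc2)c(OCc2ccccc2)c1 | starting material
6 | 1,2-bis(benzyloxy)-4-ethynylbenzene | C#Cc1ccc(OCc2ccccc2)c(OCc2ccccc2)c1 | intermediate
7 | 2-{(Z)-2-[3,4-bis(benzyloxy)phenyl]ethenyl}-1,3,2-benzodioxaborole, not isolated | O1c2ccccc2OB1/C=C\c1ccc(OCc2ccccc2)c(OCc2ccccc2)c1 | intermediate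
8 | (Z)-2-[3,4-bis(benzyloxy)phenyl]ethenylboronic acid N-(isopinocampheyl)iminodiacetate ester | CC1C([N+]34CC(=O)O[B-]3(OC(=O)C4)/C=C\c3ccc(OCc4ccccc4)c(OCc4ccccc4)c3)CC2CC1C2(C)C | intermediate
9 | 3,5-bis(benzyloxy)phenol | Oc1cc(OCc2ccccc2)cc(OCc2ccccc2)c1 | starting material
10 | 4,6-bis(benzyloxy)-2-hydroxybenzaldehyde | O=Cc1c(O)cc(OCc2ccccc2)cc1OCc1ccccc1 | intermediate
11 | 3,5-bis(benzyloxy)-2-(hydroxymethyl)phenol | OCc1c(O)cc(OCc2ccccc2)cc1OCc1ccccc1 | intermediate
12 | 3,5-bis(benzyloxy)-6-methylidenecyclohexa-2,4-dien-1-one (ortho-quinone methide), not isolated | C=C1C(=O)C=C(OCc2ccccc2)C=C1OCc1ccccc1 | intermediate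
13 | (2S,3R)-5,7-bis(benzyloxy)-2-[3,4-bis(benzyloxy)phenyl]chroman-3-ylboronic acid N-(isopinocampheyl)iminodiacetate ester (2,3-cis, same spatial arrangement as 14; the C2 descriptor differs only because boron ranks below carbon), not isolated | CC1C([N+]34CC(=O)O[B-]3(OC(=O)C4)[C@@H]3Cc4c(OCc5ccccc5)cc(OCc5ccccc5)cc4O[C@@H]3c3ccc(OCc4ccccc4)c(OCc4ccccc4)c3)CC2CC1C2(C)C | intermediate
14 | (2R,3R)-5,7-bis(benzyloxy)-2-[3,4-bis(benzyloxy)phenyl]chroman-3-ol (5,7,3',4'-tetra-O-benzyl-(−)-epicatechin) | O[C@@H]1Cc2c(OCc3ccccc3)cc(OCc3ccccc3)cc2O[C@@H]1c1ccc(OCc2ccccc2)c(OCc2ccccc2)c1 | intermediate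
15 | 4-(benzyloxy)-2-hydroxybenzaldehyde | O=Cc1ccc(OCc2ccccc2)cc1O | starting material
16 | (E)-1-(benzyloxy)-4-(2-nitroethenyl)benzene | [O-][N+](=O)/C=C/c1ccc(OCc2ccccc2)cc1 | starting material
17 | (2R)-7-(benzyloxy)-2-[4-(benzyloxy)phenyl]-3-nitro-2H-chromene | [O-][N+](=O)C1=Cc2ccc(OCc3ccccc3)cc2O[C@@H]1c1ccc(OCc2ccccc2)cc1 | intermediate
18 | sodium nitronate of (2R)-7-(benzyloxy)-2-[4-(benzyloxy)phenyl]-3-nitrochroman, not isolated | [Na+].[O-][N+]([O-])=C1Cc2ccc(OCc3ccccc3)cc2O[C@@H]1c1ccc(OCc2ccccc2)cc1 | intermediate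
19 | (2R)-7-(benzyloxy)-2-[4-(benzyloxy)phenyl]chroman-3-one | O=C1Cc2ccc(OCc3ccccc3)cc2O[C@@H]1c1ccc(OCc2ccccc2)cc1 | intermediate
20 | (2R,3R)-7-(benzyloxy)-2-[4-(benzyloxy)phenyl]chroman-3-ol | O[C@@H]1Cc2ccc(OCc3ccccc3)cc2O[C@@H]1c1ccc(OCc2ccccc2)cc1 | intermediate
21 | (2R,3R,4S)-7-(benzyloxy)-2-[4-(benzyloxy)phenyl]-4-(2-ethoxyethoxy)chroman-3-ol | O[C@@H]1[C@@H](OCCOCC)c2ccc(OCc3ccccc3)cc2O[C@@H]1c1ccc(OCc2ccccc2)cc1 | intermediate
22 | (2R,3R,4R)-7-(benzyloxy)-2-[4-(benzyloxy)phenyl]-4-{(2R,3R)-5,7-bis(benzyloxy)-2-[3,4-bis(benzyloxy)phenyl]-3-hydroxychroman-8-yl}chroman-3-ol | C(c1ccccc1)Oc1ccc([C@H]2Oc3cc(OCc4ccccc4)ccc3[C@H](c3c(OCc4ccccc4)cc(OCc4ccccc4)c4c3O[C@H](c3ccc(OCc5ccccc5)c(OCc5ccccc5)c3)[C@H](O)C4)[C@H]2O)cc1 | intermediate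
23 | (2R,3R,4R)-2-(4-hydroxyphenyl)-4-[(2R,3R)-2-(3,4-dihydroxyphenyl)-3,5,7-trihydroxychroman-8-yl]chroman-3,7-diol | Oc1ccc([C@H]2Oc3cc(O)ccc3[C@H](c3c(O)cc(O)c4c3O[C@H](c3ccc(O)c(O)c3)[C@H](O)C4)[C@H]2O)cc1 | target

**Step count and risks**
Total step count: 13. Longest linear sequence: 6 steps (steps 8, 9, 10, 11, 12, 13; equally steps 1, 2, 4, 7, 12, 13).

Steps most likely to fail:

1. Step 7 (the step that carries the proposed new method). The electron-rich quinone methide may be consumed by Friedel–Crafts self-condensation with 11 or with the product. The cis relationship may erode if bond formation becomes stepwise through a zwitterion that rotates before ring closure. Facial discrimination by the auxiliary may be insufficient. Fallback with known chemistry, from 10 back to 14: the same two bonds are made at the aldehyde oxidation level with nitrogen as the oxygen surrogate. Aldehyde 10 and commercial (E)-1,2-bis(benzyloxy)-4-(2-nitroethenyl)benzene undergo the amine-catalysed domino oxa-Michael–Henry–dehydration of step 8 to give (2R)-5,7-bis(benzyloxy)-2-[3,4-bis(benzyloxy)phenyl]-3-nitro-2H-chromene F1. NaBH4 reduction gives the sodium nitronate of the 3-nitrochroman F2, and buffered aqueous TiCl3 converts it into (2R)-5,7-bis(benzyloxy)-2-[3,4-bis(benzyloxy)phenyl]chroman-3-one F3. Reduction with LiBH(sec-Bu)3 at −78 °C, from the face opposite to the 2-aryl group, returns to 14.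

2. Step 8. Enantioinduction in the oxa-Michael step may be poor, and the C2 configuration may erode through reversible amine addition and ring opening of the nitrochromene. Fallback, from 15 back to 19: the nitroalkene is replaced by an enal under iminium/enamine catalysis, and the extra carbon is excised oxidatively. (E)-3-[4-(benzyloxy)phenyl]prop-2-enal F4 is made from commercial 4-(benzyloxy)benzaldehyde by Wittig reaction with (triphenylphosphoranylidene)acetaldehyde. It condenses with 15 under α,α-diphenylprolinol trimethylsilyl ether/2-nitrobenzoic acid catalysis (domino oxa-Michael/aldol condensation; catalyst antipode chosen for 2R) to give (2R)-7-(benzyloxy)-2-[4-(benzyloxy)phenyl]-2H-chromene-3-carbaldehyde F5. Dakin-type Baeyer–Villiger oxidation with mCPBA gives the enol formate (2R)-7-(benzyloxy)-2-[4-(benzyloxy)phenyl]-2H-chromen-3-yl formate F6. Mild methanolysis (KHCO3, MeOH, 0 °C) releases ketone 19.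

3. Step 12. Ionisation of the less stabilised 5-deoxy C4 acetal may be slow, so that self-condensation of the donor and attack through C6 of 14 compete. Fallback, from 21 back to 22: the oxygen leaving group is exchanged for sulfur and activated by a thiophile under neutral conditions. Compound 21 with phenylmethanethiol and BF3·OEt2 gives (2R,3S,4S)-4-(benzylsulfanyl)-7-(benzyloxy)-2-[4-(benzyloxy)phenyl]chroman-3-ol F7. Stoichiometric AgBF4 in THF at 0 °C in the presence of 14 then generates the C4 cation irreversibly and should give 22.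

**Further compounds**
F1 | step 7 | (2R)-5,7-bis(benzyloxy)-2-[3,4-bis(benzyloxy)phenyl]-3-nitro-2H-chromene | [O-][N+](=O)C1=Cc2c(OCc3ccccc3)cc(OCc3ccccc3)cc2O[C@@H]1c1ccc(OCc2ccccc2)c(OCc2ccccc2)c1
F2 | step 7 | sodium nitronate of (2R)-5,7-bis(benzyloxy)-2-[3,4-bis(benzyloxy)phenyl]-3-nitrochroman | [Na+].[O-][N+]([O-])=C1Cc2c(OCc3ccccc3)cc(OCc3ccccc3)cc2O[C@@H]1c1ccc(OCc2ccccc2)c(OCc2ccccc2)c1
F3 | step 7 | (2R)-5,7-bis(benzyloxy)-2-[3,4-bis(benzyloxy)phenyl]chroman-3-one | O=C1Cc2c(OCc3ccccc3)cc(OCc3ccccc3)cc2O[C@@H]1c1ccc(OCc2ccccc2)c(OCc2ccccc2)c1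
F4 | step 8 | (E)-3-[4-(benzyloxy)phenyl]prop-2-enal | O=C/C=C/c1ccc(OCc2ccccc2)cc1
F5 | step 8 | (2R)-7-(benzyloxy)-2-[4-(benzyloxy)phenyl]-2H-chromene-3-carbaldehyde | O=CC1=Cc2ccc(OCc3ccccc3)cc2O[C@@H]1c1ccc(OCc2ccccc2)cc1
F6 | step 8 | (2R)-7-(benzyloxy)-2-[4-(benzyloxy)phenyl]-2H-chromen-3-yl formate | O=COC1=Cc2ccc(OCc3ccccc3)cc2O[C@@H]1c1ccc(OCc2ccccc2)cc1
F7 | step 12 | (2R,3S,4S)-4-(benzylsulfanyl)-7-(benzyloxy)-2-[4-(benzyloxy)phenyl]chroman-3-ol | O[C@@H]1[C@@H](SCc2ccccc2)c2ccc(OCc3ccccc3)cc2O[C@@H]1c1ccc(OCc2ccccc2)cc1
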